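You asked for a quick number.

Z 20 mM (fed, over 2.5 min); L 15 µM; X 38 µM; time 2.0 h; the fed solution adds 0.25 times the starting volume

    Z + L ⇌ Q + L, rate k1*[Z]*[L] forward; the back reaction follows from the equilibrium constant (K1 = 1.3, k1 = 440 M⁻¹ s⁻¹)
    Q ⇌ D (K2 = 2.3, k2 = 0.012 s⁻¹)
    D + L ⇌ J + L, rate k3*[L]*[D] forward; the back reaction follows from the equilibrium constant (K3 = 0.074, k3 = 96 M⁻¹ s⁻¹)
    J + L ⇌ Z + L, rate k4*[L]*[J] forward; the back reaction follows from the equilibrium constant (k4 = 3200 M⁻¹ s⁻¹)
    L + X ⇌ L.X (K5 = 1.4 × 10⁵ M⁻¹, k5 = 550 M⁻¹ s⁻¹)

- why nothing more happens at 2.0 h, or that something still does (it is still moving / forward and back rates have come level / all of Z has reacted / no working catalyst is left)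
- amount of Q at 2.0 h, in percent of the Z charged
- amount of D at 2.0 h, in percent of the Z charged

- amounts are per litre of the starting volume; all of the dose is in the solution fed
- the reaction counts as stopped when no species that holds the Z changes by six tenths of a point or more over the second half of the time
- run time (flask): 2.0 h

Your hunch was that X, by holding L, would leave this flask still moving at the end, so I looked at the clock first. I took 5.3, the binding constant of X times c_X at the start, as a rough ratio of held to free catalyst, which left a c_L of about 2.37 µM, and with that value the slowest single exchange, Z with Q, had a relaxation half-life of 6.25 min. Taking that one exchange as the clock of the whole round, I counted 19.2 such half-lives in the run, and since each one takes 0.301 off the logarithm of the distance from rest, my estimate was a fall of about 5.78 powers of ten in that distance.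

So I reckoned the end by thermodynamic control, as a ladder of logarithms. Going round from Z at nought and adding the logarithm of each equilibrium constant on the way to J, Q stood at 0.114, D at 0.476 and J at −0.655. Taking the antilogarithms gave 23.6% for Q and 54.3% for D. I called such a figure the rest share, the weight of a species' rung over the sum of the weights of Z, Q, D and J, and its expression has no c_L in it, so in my reckoning X moved the clock and left the number alone.

The forecast answered forward and back rates have come level, with 23.6% of Q and 54.3% of D, holding that “the yields follow from the equilibrium constants alone”.

The simulation gave forward and back rates have come level, with 23.6% of Q and 54.3% of D.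

This flask had come to rest with X holding 75.0% of the catalyst: Q read 23.6% at 1.00 h and 23.6% at 2.00 h, and when left until 20.0 h it read 23.6%, a change of 0 percentage points over the added time, which left it 2.4 × 10⁻⁶ points from its rest share of 23.6%, while D, at 54.3%, lay 3.4 × 10⁻⁶ points from 54.3%. The neighbour flask, with 0.0060 mM of L in place of 15 µM, ended at 2.00 h with 23.5% of Q, 0.12 points from the same rest share.

The constants used here belong to no real substance.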